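The route rests on cutting the bond between the quaternary carbon C3 and the chain methylene C4 (dodecadienedione numbering, aryl ketone = C1). Because C3 bears a vinyl group, C3 and the two vinyl carbons are treated as a transposed allyl unit. A copper-catalysed, enantioselective SN2′ allyl–alkyl coupling joins a primary (E)-allyl chloride holding the benzene ring to an alkyl-9-BBN made in the flask from the terminal alkene of a C11 triene. One operation forms C3–C4, the all-carbon stereocentre and the vinyl group. In the precursors both ketones are silyl-protected carbinols, the phenols are TIPS ethers, and C3 is still a flat alkene carbon.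

Key step: step 9

The bisphosphine enantiomer that gives the (3R) product from the (E)-chloride in step 9 is chosen by a trial run. The carbinol centres at C1 and C9 are carried as racemic or epimeric mixtures because both are oxidised in step 11.

**Fragment A (aryl half)**

Step 1
Reactants: 1 2,4-dihydroxybenzaldehyde
Product: 2 2,4-bis(triisopropylsilyloxy)benzaldehyde
Conditions: TIPSCl, imidazole, DMAP (cat.), DMF, rt
Reagents that add atoms: chlorotriisopropylsilane, CC(C)[Si](Cl)(C(C)C)C(C)C
Why: Imidazole-promoted silylation blocks both acidic phenols for the organometallic steps, and the bulky aryl TIPS ethers should resist the Lewis acids and the alkoxide used later while remaining cleavable by fluoride at the end.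

Step 2
Reactants: 2 2,4-bis(triisopropylsilyloxy)benzaldehyde; 3 propargyl bromide
Product: 5 1-[2,4-bis(triisopropylsilyloxy)phenyl]but-3-yn-1-ol (racemic), via allenylzinc bromide 4 (not isolated)
Conditions: Zn dust, THF, 0 °C to rt; aq NH4Cl
Reagents that add atoms: none
Why: Barbier-type zinc propargylation, in which allenylzinc bromide 4 adds to the aldehyde through a cyclic SE2′ transition state to give the homopropargylic alcohol; the carbinol centre is made racemic on purpose because it becomes the ketone in step 11.

Step 3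
Reactants: 5 1-[2,4-bis(triisopropylsilyloxy)phenyl]but-3-yn-1-ol
Product: 6 1-[2,4-bis(triisopropylsilyloxy)phenyl]-1-(triethylsilyloxy)but-3-yne (racemic)
Conditions: TESCl, imidazole, DMAP (cat.), DMF, 0 °C to rt
Reagents that add atoms: chlorotriethylsilane, CC[Si](Cl)(CC)CC
Why: Standard silylation masks the future aryl ketone as a secondary alkyl TES ether, which is more acid-labile than the aryl TIPS ethers and can therefore be removed selectively in step 10.

Step 4
Reactants: 6 1-[2,4-bis(triisopropylsilyloxy)phenyl]-1-(triethylsilyloxy)but-3-yne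
Product: 8 (2E)-5-[2,4-bis(triisopropylsilyloxy)phenyl]-3-methyl-5-(triethylsilyloxy)pent-2-en-1-ol (racemic), via alkenyldimethylalane 7 (not isolated)
Conditions: Me3Al, Cp2ZrCl2 (cat.), CH2Cl2, 0 °C to rt; then (CH2O)n, THF, 0 °C to rt; aq potassium sodium tartrate
Reagents that add atoms: trimethylaluminium, C[Al](C)C; paraformaldehyde (as formaldehyde), C=O
Why: Negishi zirconium-catalysed methylalumination adds methyl and aluminium syn across the terminal alkyne with aluminium at the terminal carbon, which fixes the E trisubstituted alkene, and alkenylalane 7 is hydroxymethylated by formaldehyde with retention of geometry.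

Step 5
Reactants: 8 (2E)-5-[2,4-bis(triisopropylsilyloxy)phenyl]-3-methyl-5-(triethylsilyloxy)pent-2-en-1-ol
Product: 10 (3E)-1-[2,4-bis(triisopropylsilyloxy)phenyl]-5-chloro-3-methyl-1-(triethylsilyloxy)pent-3-ene (racemic), via allylic mesylate 9 (not isolated)
Conditions: MsCl, 2,4,6-collidine, LiCl, DMF, 0 °C
Reagents that add atoms: lithium chloride, [Li+].[Cl-]
Why: Mesylation followed by SN2 displacement with chloride in the same flask under buffered conditions should give the primary allyl chloride without allylic transposition or loss of the E geometry.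

**Fragment B (C11 half)**

Step 6
Reactants: 11 3-methylbut-2-enal; 3 propargyl bromide
Product: 13 6-methylhept-5-en-1-yn-4-ol (racemic), via allenylmagnesium bromide 12 (not isolated)
Conditions: 3, Mg turnings, HgCl2 (cat.), Et2O, 0 °C; then 11, −78 °C to 0 °C; aq NH4Cl
Reagents that add atoms: none
Why: Grignard propargylation, in which allenylmagnesium bromide 12, formed from propargyl bromide on mercury-activated magnesium, adds as a hard nucleophile in 1,2-fashion to the enal through a cyclic SE2′ transition state to give the homopropargylic alcohol; the racemic carbinol centre is erased in step 11.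

Step 7
Reactants: 13 6-methylhept-5-en-1-yn-4-ol
Product: 14 6-methyl-4-(triethylsilyloxy)hept-5-en-1-yne (racemic)
Conditions: TESCl, imidazole, CH2Cl2, 0 °C to rt
Reagents that add atoms: chlorotriethylsilane, CC[Si](Cl)(CC)CC
Why: Standard silylation masks the allylic carbinol (the future enone carbonyl) so that it survives the alane, the borane and the ethoxide of the following steps.

Step 8
Reactants: 14 6-methyl-4-(triethylsilyloxy)hept-5-en-1-yne; 15 vinyl bromide
Product: 17 (3E)-4,8-dimethyl-6-(triethylsilyloxy)nona-1,3,7-triene (racemic), via alkenyldimethylalane 16 (not isolated)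
Conditions: Me3Al, Cp2ZrCl2 (cat.), CH2Cl2, 0 °C to rt; then vinyl bromide, ZnCl2, Pd(PPh3)4 (cat.), THF, rt
Reagents that add atoms: trimethylaluminium, C[Al](C)C
Why: Negishi methylalumination (syn, aluminium at the terminus) followed by Negishi cross-coupling of alkenylalane 16 with vinyl bromide, with zinc chloride relaying the alkenyl group to zerovalent palladium, should give the (3E)-1,3-diene with retention of alkene geometry.

**Union and endgame**

Step 9
Reactants: 17 (3E)-4,8-dimethyl-6-(triethylsilyloxy)nona-1,3,7-triene; 10 (3E)-1-[2,4-bis(triisopropylsilyloxy)phenyl]-5-chloro-3-methyl-1-(triethylsilyloxy)pent-3-ene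
Product: 20 (3R,6E)-1-[2,4-bis(triisopropylsilyloxy)phenyl]-3-ethenyl-3,7,11-trimethyl-1,9-bis(triethylsilyloxy)dodeca-6,10-diene (mixture of C1 and C9 epimers), via B-alkyl-9-BBN 18 (not isolated), via potassium B-ethoxy borate 19 (not isolated)
Conditions: 17 (slight excess), 9-BBN dimer, THF, 0 °C to rt; then EtOK, (CuOTf)2·C6H5CH3 (cat.), DTBM-MeO-BIPHEP (cat., the enantiomer that delivers 20), 10, 1,4-dioxane, 25 °C
Reagents that add atoms: none
Why: 9-BBN adds anti-Markovnikov to the only monosubstituted alkene of 17 (C1=C2), ethoxide converts borane 18 into borate 19, which passes its primary alkyl group to the bisphosphine-bound monovalent copper, and the neutral alkylcopper adds across the alkene of 10 with carbon going to the γ-carbon and then expels chloride from the α-carbon, so that the double bond moves to the chain end. The closest known reaction type is the copper-catalysed enantioselective γ-selective (SN2′) allyl–alkyl coupling of γ,γ-disubstituted primary allyl chlorides with alkyl-9-BBN reagents, an established way to vinyl-bearing all-carbon quaternary centres from terminal alkenes. No ring is closed. The new stereocentre C3 is set by the catalyst: the C2-symmetric ligand shields one face of the trisubstituted alkene, and the single E geometry fixed in step 4 ensures that the methyl group and the C2 methylene are presented in one way only. The step needs γ over α attack, which the addition–elimination pathway of the alkylcopper at a primary chloride should secure, and face selectivity that the racemic carbinol centre of 10 does not override, which its separation from the alkene by a methylene group and the bulk of the ligand should secure. Silyl ethers tolerate the borate and ethoxide, the trisubstituted alkenes are not hydroborated at room temperature, and the stereoisomers at C1 and C9 converge in step 11.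

Step 10
Reactants: 20 (3R,6E)-1-[2,4-bis(triisopropylsilyloxy)phenyl]-3-ethenyl-3,7,11-trimethyl-1,9-bis(triethylsilyloxy)dodeca-6,10-diene
Product: 21 (3R,6E)-1-[2,4-bis(triisopropylsilyloxy)phenyl]-3-ethenyl-3,7,11-trimethyldodeca-6,10-diene-1,9-diol (mixture of C1 and C9 epimers)
Conditions: PPTS (cat.), MeOH/CH2Cl2, 0 °C to rt
Reagents that add atoms: none
Why: Mild acid-catalysed methanolysis should cleave the two secondary alkyl TES ethers, while aryl TIPS ethers are inert to pyridinium tosylate.

Step 11
Reactants: 21 (3R,6E)-1-[2,4-bis(triisopropylsilyloxy)phenyl]-3-ethenyl-3,7,11-trimethyldodeca-6,10-diene-1,9-diol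
Product: 22 (3R,6E)-1-[2,4-bis(triisopropylsilyloxy)phenyl]-3-ethenyl-3,7,11-trimethyldodeca-6,10-diene-1,9-dione
Conditions: DMP, NaHCO3, CH2Cl2, 0 °C to rt
Reagents that add atoms: none
Why: Dess–Martin oxidation under bicarbonate buffer should turn the benzylic and the allylic carbinol into the two ketones without moving the C6=C7 double bond into conjugation, and the carbinol epimers converge to one compound that keeps only the C3 stereocentre.

Step 12
Reactants: 22 (3R,6E)-1-[2,4-bis(triisopropylsilyloxy)phenyl]-3-ethenyl-3,7,11-trimethyldodeca-6,10-diene-1,9-dione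
Product: 23 (3R,6E)-1-(2,4-dihydroxyphenyl)-3-ethenyl-3,7,11-trimethyldodeca-6,10-diene-1,9-dione
Conditions: TBAF, AcOH, THF, 0 °C
Reagents that add atoms: none
Why: Fluoride-induced desilylation of the two aryl TIPS ethers should be fast because the acyl-substituted phenoxides are good leaving groups at silicon, and the acetic acid buffer keeps the medium from isomerising the β,γ-unsaturated ketone, while C3 carries no acidic hydrogen and cannot epimerise.

**Compound list**

1 | 2,4-dihydroxybenzaldehyde | O=Cc1ccc(O)cc1O | starting material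
2 | 2,4-bis(triisopropylsilyloxy)benzaldehyde | O=Cc1ccc(O[Si](C(C)C)(C(C)C)C(C)C)cc1O[Si](C(C)C)(C(C)C)C(C)C | intermediate
3 | propargyl bromide | C#CCBr | starting material
4 | allenylzinc bromide | C=C=C[Zn]Br | intermediate
5 | 1-[2,4-bis(triisopropylsilyloxy)phenyl]but-3-yn-1-ol (racemic) | C#CCC(O)c1ccc(O[Si](C(C)C)(C(C)C)C(C)C)cc1O[Si](C(C)C)(C(C)C)C(C)C | intermediate
6 | 1-[2,4-bis(triisopropylsilyloxy)phenyl]-1-(triethylsilyloxy)but-3-yne (racemic) | C#CCC(O[Si](CC)(CC)CC)c1ccc(O[Si](C(C)C)(C(C)C)C(C)C)cc1O[Si](C(C)C)(C(C)C)C(C)C | intermediate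
7 | dimethyl{(1E)-4-[2,4-bis(triisopropylsilyloxy)phenyl]-2-methyl-4-(triethylsilyloxy)but-1-en-1-yl}alane | C[Al](C)/C=C(\C)CC(O[Si](CC)(CC)CC)c1ccc(O[Si](C(C)C)(C(C)C)C(C)C)cc1O[Si](C(C)C)(C(C)C)C(C)C | intermediate
8 | (2E)-5-[2,4-bis(triisopropylsilyloxy)phenyl]-3-methyl-5-(triethylsilyloxy)pent-2-en-1-ol (racemic) | OC/C=C(\C)CC(O[Si](CC)(CC)CC)c1ccc(O[Si](C(C)C)(C(C)C)C(C)C)cc1O[Si](C(C)C)(C(C)C)C(C)C | intermediate
9 | (2E)-5-[2,4-bis(triisopropylsilyloxy)phenyl]-3-methyl-5-(triethylsilyloxy)pent-2-en-1-yl methanesulfonate | CS(=O)(=O)OC/C=C(\C)CC(O[Si](CC)(CC)CC)c1ccc(O[Si](C(C)C)(C(C)C)C(C)C)cc1O[Si](C(C)C)(C(C)C)C(C)C | intermediate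
10 | (3E)-1-[2,4-bis(triisopropylsilyloxy)phenyl]-5-chloro-3-methyl-1-(triethylsilyloxy)pent-3-ene (racemic) | ClC/C=C(\C)CC(O[Si](CC)(CC)CC)c1ccc(O[Si](C(C)C)(C(C)C)C(C)C)cc1O[Si](C(C)C)(C(C)C)C(C)C | intermediate
11 | 3-methylbut-2-enal | CC(C)=CC=O | starting material
12 | allenylmagnesium bromide | C=C=C[Mg]Br | intermediate
13 | 6-methylhept-5-en-1-yn-4-ol (racemic) | C#CCC(O)C=C(C)C | intermediate
14 | 6-methyl-4-(triethylsilyloxy)hept-5-en-1-yne (racemic) | C#CCC(O[Si](CC)(CC)CC)C=C(C)C | intermediate
15 | vinyl bromide | C=CBr | starting material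
16 | dimethyl[(1E)-2,6-dimethyl-4-(triethylsilyloxy)hepta-1,5-dien-1-yl]alane | C[Al](C)/C=C(\C)CC(O[Si](CC)(CC)CC)C=C(C)C | intermediate
17 | (3E)-4,8-dimethyl-6-(triethylsilyloxy)nona-1,3,7-triene (racemic) | C=C/C=C(\C)CC(O[Si](CC)(CC)CC)C=C(C)C | intermediate
18 | 9-[(3E)-4,8-dimethyl-6-(triethylsilyloxy)nona-3,7-dien-1-yl]-9-borabicyclo[3.3.1]nonane | B1(CC/C=C(\C)CC(O[Si](CC)(CC)CC)C=C(C)C)C2CCCC1CCC2 | intermediate
19 | potassium 9-[(3E)-4,8-dimethyl-6-(triethylsilyloxy)nona-3,7-dien-1-yl]-9-ethoxy-9-boranuidabicyclo[3.3.1]nonane | [K+].CCO[B-]1(CC/C=C(\C)CC(O[Si](CC)(CC)CC)C=C(C)C)C2CCCC1CCC2 | intermediate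
20 | (3R,6E)-1-[2,4-bis(triisopropylsilyloxy)phenyl]-3-ethenyl-3,7,11-trimethyl-1,9-bis(triethylsilyloxy)dodeca-6,10-diene (C1 and C9 epimers) | C=C[C@](C)(CC/C=C(\C)CC(O[Si](CC)(CC)CC)C=C(C)C)CC(O[Si](CC)(CC)CC)c1ccc(O[Si](C(C)C)(C(C)C)C(C)C)cc1O[Si](C(C)C)(C(C)C)C(C)C | intermediate
21 | (3R,6E)-1-[2,4-bis(triisopropylsilyloxy)phenyl]-3-ethenyl-3,7,11-trimethyldodeca-6,10-diene-1,9-diol (C1 and C9 epimers) | C=C[C@](C)(CC/C=C(\C)CC(O)C=C(C)C)CC(O)c1ccc(O[Si](C(C)C)(C(C)C)C(C)C)cc1O[Si](C(C)C)(C(C)C)C(C)C | intermediate
22 | (3R,6E)-1-[2,4-bis(triisopropylsilyloxy)phenyl]-3-ethenyl-3,7,11-trimethyldodeca-6,10-diene-1,9-dione | C=C[C@](C)(CC/C=C(\C)CC(=O)C=C(C)C)CC(=O)c1ccc(O[Si](C(C)C)(C(C)C)C(C)C)cc1O[Si](C(C)C)(C(C)C)C(C)C | intermediate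
23 | (3R,6E)-1-(2,4-dihydroxyphenyl)-3-ethenyl-3,7,11-trimethyldodeca-6,10-diene-1,9-dione | C=C[C@](C)(CC/C=C(\C)CC(=O)C=C(C)C)CC(=O)c1ccc(O)cc1O | target

**Count and risks**

Total step count: 12. Longest linear sequence: 9 steps (steps 1–5, then 9–12).

Steps most likely to fail:

Step 9. The face selectivity at the γ-carbon may be incomplete, above all in the carbinol epimer of 10 that is mismatched with the ligand. Transmetalation or addition at the hindered γ,γ-disubstituted alkene may be slow enough for α-substitution or a second hydroboration of the diene to compete. The fallback keeps the same bond formation but brings the nucleophile in as a hard organomagnesium reagent with a different ligand class; it sets out from 17 and 10 and comes back at 20. Triene 17 is hydroborated with 9-BBN to borane 18, which is oxidised with NaBO3 to (3E)-4,8-dimethyl-6-(triethylsilyloxy)nona-3,7-dien-1-ol F1. This is converted with I2, PPh3 and imidazole into (3E)-1-iodo-4,8-dimethyl-6-(triethylsilyloxy)nona-3,7-diene F2 and then with Mg in Et2O into [(3E)-4,8-dimethyl-6-(triethylsilyloxy)nona-3,7-dien-1-yl]magnesium iodide F3. Slow addition of F3 to chloride 10 with copper thiophene-2-carboxylate, Cu(O2CC4H3S), a salt of monovalent copper, and a chiral phosphoramidite ligand in CH2Cl2 at −78 °C should give 20 by Grignard-based enantioselective SN2′ allylic alkylation.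

Step 4. Methylalumination of the hindered homopropargylic ether may stall, the electron-rich benzylic C–O bond may ionise under the Lewis acidic aluminium and zirconium species, or the alkenylalane may be captured poorly by formaldehyde. The fallback builds the same E allylic alcohol by a vinylogous aldol instead of alkyne carbometalation; it sets out from 2 and comes back at 8. Methyl 3-methylbut-2-enoate is converted with LiN(i-Pr)2 and TMSCl into 1-methoxy-3-methyl-1-(trimethylsilyloxy)buta-1,3-diene F4. Its γ-selective vinylogous Mukaiyama aldol addition to aldehyde 2 with BF3·OEt2 at −78 °C should give methyl (2E)-5-[2,4-bis(triisopropylsilyloxy)phenyl]-5-hydroxy-3-methylpent-2-enoate F5. Silylation with TESCl and imidazole gives methyl (2E)-5-[2,4-bis(triisopropylsilyloxy)phenyl]-3-methyl-5-(triethylsilyloxy)pent-2-enoate F6, and reduction with i-Bu2AlH at −78 °C gives 8.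

Step 10. The acid may ionise the electron-rich benzylic carbinol or the allylic carbinol (solvolysis, allylic transposition), or the hindered benzylic TES ether may be cleaved incompletely. The fallback replaces acid methanolysis by oxidative deprotection; it sets out from 20 and comes back at 22. Treatment of 20 with IBX in DMSO should cleave the secondary TES ethers and oxidise the freed alcohols in the same flask, giving diketone 22 directly, so the free carbinols do not sit in acid and no new compound (F0) is made.

Further compounds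
F1 | step 9 | (3E)-4,8-dimethyl-6-(triethylsilyloxy)nona-3,7-dien-1-ol | OCC/C=C(\C)CC(O[Si](CC)(CC)CC)C=C(C)C
F2 | step 9 | (3E)-1-iodo-4,8-dimethyl-6-(triethylsilyloxy)nona-3,7-diene | ICC/C=C(\C)CC(O[Si](CC)(CC)CC)C=C(C)C
F3 | step 9 | [(3E)-4,8-dimethyl-6-(triethylsilyloxy)nona-3,7-dien-1-yl]magnesium iodide | I[Mg]CC/C=C(\C)CC(O[Si](CC)(CC)CC)C=C(C)C
F4 | step 4 | 1-methoxy-3-methyl-1-(trimethylsilyloxy)buta-1,3-diene | C=C(C)C=C(OC)O[Si](C)(C)C
F5 | step 4 | methyl (2E)-5-[2,4-bis(triisopropylsilyloxy)phenyl]-5-hydroxy-3-methylpent-2-enoate | COC(=O)/C=C(\C)CC(O)c1ccc(O[Si](C(C)C)(C(C)C)C(C)C)cc1O[Si](C(C)C)(C(C)C)C(C)C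
F6 | step 4 | methyl (2E)-5-[2,4-bis(triisopropylsilyloxy)phenyl]-3-methyl-5-(triethylsilyloxy)pent-2-enoate | COC(=O)/C=C(\C)CC(O[Si](CC)(CC)CC)c1ccc(O[Si](C(C)C)(C(C)C)C(C)C)cc1O[Si](C(C)C)(C(C)C)C(C)C
F0 | step 10 | none | none
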